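Slowness in these flasks can come from a dying catalyst as well as from a lack of reagent. The winter run levels off near 15.3% with 84.7% of the starting material unconverted and second substrate in excess, so its reading points to a dying enzyme. The dusk run, at 0.48 equiv, is still climbing at 36.1% after 20.0 min.

| setting | dusk | winter | Friday's | Monday's | Thursday's | Saturday's | Sunday's |
|---|---|---|---|---|---|---|---|
| starting material | 0.10 M | 0.10 M | 0.10 M | 0.10 M | 0.10 M | 0.10 M | 0.10 M |
| second substrate | 0.48 equiv | 2.8 equiv | 0.400 equiv | 0.600 equiv | 0.800 equiv | 1.20 equiv | 2.00 equiv |
| enzyme | 0.01 mol% | 0.01 mol% | 0.01 mol% | 0.01 mol% | 0.01 mol% | 0.01 mol% | 0.01 mol% |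
| remark | run made earlier | run made earlier |  |  |  |  |  |
| time |  |  | 40 min | 40 min | 40 min | 40 min | 40 min |

- dusk (time / min: product / %): 2.00: 6.7; 5.00: 14.2; 10.0: 24.5; 15.0: 31.9; 20.0: 36.1
- winter (time / min: product / %): 4.00: 11.9; 8.00: 14.3; 12.0: 15.7; 15.0: 15.3; 20.0: 15.3

(standard deviation of a reading: 0.5 percentage points)

- "hardly changes" means that all values lie within two and a half points (for a concentration: within two and a half percent of the largest)

1. amount of product at the end, in percent of the starting material charged for Friday's, Monday's, Thursday's, Saturday's, Sunday's, in this order
2. how the row runs (rises, then falls / falls all the way / rises all the way / falls, then rises / hardly changes)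

Two times can be read from the winter run, and their ratio gives that plateau. The first is the life of the enzyme, from the approach to the plateau:

life = 4.00 min / ln(plateau / (plateau − first reading)) = 2.66 min

The second is the filling time, which the opening rate would need for the whole charge:

filling time = life / plateau = 17.4 min

The plateau is the ratio of the two, and 17.4 min is longer than 2.66 min, so the winter flask stops early. This reckoning assumes that second substrate shortens the life in proportion to its equivalents and leaves the filling time unchanged. The capacity, defined as plateau fraction times equivalents of second substrate, is then constant:

capacity = 15.3% × 2.8 equiv = 0.428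

log(plateau) = −0.368 − log(equivalents)

The slope is minus one. If each product takes one second substrate, that reagent is the limiting reagent at low dose, and product cannot exceed its equivalents as a fraction of the charge. In this reckoning the row follows the lower ceiling. The charge gives 0.400 on Friday's and 0.600 on Monday's, where capacity would allow 71.4%. Capacity gives 53.5% on Thursday's, 35.7% on Saturday's and 21.4% on Sunday's. So the reckoned row rises, then falls.

The forecast, holding that “excess second substrate kills the enzyme”, gives 38%, 49%, 47%, 34% and 21%, a row described as rises, then falls, with its Thursday's value lower than the 53.5% reckoned here.

The flasks give 37.8%, 51.4%, 53.8%, 38.4% and 21.7%, a row described as rises, then falls.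

    second substrate + starting complex ⇌ ternary complex (K = 39.7 /M, k = 33700 /M/min)
    starting complex → spent catalyst A (k = 0.0241 /min)
    second substrate + ternary complex → spent catalyst B (k = 1.78 /M/min)
    starting material + enzyme ⇌ starting complex (K = 500 /M, k = 3.53 × 10⁵ /M/min)
    ternary complex → enzyme + product (k = 743 /min)

Sunday's flask stops short because of the turning of second substrate + ternary complex into spent catalyst B: with that step taken away, its product goes from 21.7% to >99.9%. Product and that death both leave from the ternary complex, so its amount cancels and, with second substrate held at its charge, the constants give a capacity of 0.417. Sunday's flask shows 0.434. Saturday's flask shows 0.461, with 68% of its second substrate left and 92.8% of its catalyst as spent catalyst B.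

The numbers in the tables were computed for an exercise, noise included.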